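**Strategy.** Everything rests on cutting C2–C3 of the 3(2H)-furanone ring. C3 is an acyl carbon that already carries the C10 oxygen, so the ring oxygen can be stored as the ester oxygen of a nine-membered (Z)-enoate lactone (O10, C3–C10) whose quaternary C10 bears an acetyl group (C1, C2). In one operation the acetyl enolate attacks the lactone carbonyl and water is lost: C2–C3 forms, and with it the furanone and the ten-membered carbocycle C1–C10. The precursor already holds the trans α-methylene lactone, the 8R methacrylate and a C15 silyl ether, so a single desilylation finishes the synthesis.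

Key step: step 16

Numbering: atoms are numbered as in the target (C1 ketone, C2=C3 furanone enol ether, C4=C5, C6 lactone carbinol, C7, C8 ester carbinol, C9, C10 quaternary carbon, C11=C13 methylene, C12 lactone carbonyl, C14 methyl, C15 hydroxymethyl; O6, O8, O10 sit on the carbons of the same number).

Assumption: (R,R)-ProPhenol is taken to direct the alkynylzinc to the Re face of the enal, as it does in other aldehyde alkynylations; if the sense were opposite, (S,S)-ProPhenol would be used with no other change.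

**Route**

Step 1
Reactants: 1 (E)-3-methylpent-2-en-4-yn-1-ol
Product: 2 [(2S,3S)-3-ethynyl-3-methyloxiran-2-yl]methanol
Conditions: Ti(OiPr)4 (cat.), L-(+)-diethyl tartrate, t-BuOOH, 4 Å MS, CH2Cl2, −20 °C
Reagents that add atoms: tert-butyl hydroperoxide, CC(C)(C)OO
Why: Sharpless asymmetric epoxidation of an (E)-trisubstituted allylic alcohol; with L-(+)-tartrate the oxygen is delivered to the same alkene face as in geraniol, which sets the quaternary carbon (future C10) in the required sense, and the alkyne is inert to the titanium–peroxide system.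

Step 2
Reactants: 2 [(2S,3S)-3-ethynyl-3-methyloxiran-2-yl]methanol
Product: 3 (3R)-3-methylpent-4-yne-1,3-diol
Conditions: LiBHEt3, THF, 0 °C → rt
Reagents that add atoms: none
Why: Hydride opening of a trisubstituted epoxide at its less substituted carbon (SN2 at C2 of the oxirane); the quaternary propargylic C–O bond is not broken, so C10 keeps its configuration, and a borohydride, unlike an aluminium hydride, does not hydrometalate the propargylic alkyne.

Step 3
Reactants: 3 (3R)-3-methylpent-4-yne-1,3-diol
Product: 4 (3R)-3-hydroxy-3-methylpent-4-ynal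
Conditions: TEMPO (10 mol%), PhI(OAc)2, CH2Cl2, rt; solution used at once
Reagents that add atoms: none
Why: Oxoammonium (TEMPO) oxidation converts only the primary hydroxyl, since the tertiary one has no carbinol hydrogen; the β-hydroxy aldehyde is not stored, to avoid dehydration.

Step 4
Reactants: 5 (E)-but-2-enal, 6 tert-butyldimethyl(prop-2-yn-1-yloxy)silane
Product: 7 (4S,5E)-1-[(tert-butyldimethylsilyl)oxy]hept-5-en-2-yn-4-ol
Conditions: Me2Zn, (R,R)-ProPhenol (10 mol%), Ph3P=O (20 mol%), toluene, 0 °C
Reagents that add atoms: none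
Why: Zinc–ProPhenol-catalysed asymmetric alkynylation of an enal; the dinuclear zinc complex binds aldehyde and zinc acetylide and delivers the alkynyl group to the Re face, which sets C6 as the 4S carbinol.

Step 5
Reactants: 7 (4S,5E)-1-[(tert-butyldimethylsilyl)oxy]hept-5-en-2-yn-4-ol
Product: 9 (2Z,4S,5E)-1-[(tert-butyldimethylsilyl)oxy]-2-iodohepta-2,5-dien-4-ol, via cyclic alkenylalanate 8 (not isolated)
Conditions: NaAlH2(OCH2CH2OCH3)2, THF, 0 °C → rt; then I2, THF, −78 °C
Reagents that add atoms: iodine, II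
Why: Hydroxyl-directed trans-hydroalumination of a propargylic alcohol, then iodinolysis of the C–Al bond with retention; aluminium goes to the distal alkyne carbon (C4) and hydrogen to C5, so iodine ends cis to C6, which fixes the future (Z) C4=C5 geometry.

Step 6
Reactants: 9 (2Z,4S,5E)-1-[(tert-butyldimethylsilyl)oxy]-2-iodohepta-2,5-dien-4-ol
Product: 10 (2Z,4S,5E)-1-[(tert-butyldimethylsilyl)oxy]-2-iodo-4-[(triethylsilyl)oxy]hepta-2,5-diene
Conditions: Et3SiCl, imidazole, CH2Cl2, 0 °C
Reagents that add atoms: chlorotriethylsilane, CC[Si](Cl)(CC)CC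
Why: Silyl ether formation at the secondary alcohol masks O6, so that the carboxyl introduced next cannot lactonise onto it.

Step 7
Reactants: 10 (2Z,4S,5E)-1-[(tert-butyldimethylsilyl)oxy]-2-iodo-4-[(triethylsilyl)oxy]hepta-2,5-diene, 11 di-tert-butyl dicarbonate
Product: 13 tert-butyl (2Z,4S,5E)-2-{[(tert-butyldimethylsilyl)oxy]methyl}-4-[(triethylsilyl)oxy]hepta-2,5-dienoate, via alkenylmagnesium chloride 12 (not isolated)
Conditions: i-PrMgCl·LiCl, THF, −40 → −20 °C; then 11, −20 °C → rt
Reagents that add atoms: none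
Why: Iodine–magnesium exchange of the alkenyl iodide with the turbo-Grignard reagent retains the alkene geometry, and acylation of the alkenylmagnesium by Boc2O gives the tert-butyl ester, so C3 enters cis to C6.

Step 8
Reactants: 13 tert-butyl (2Z,4S,5E)-2-{[(tert-butyldimethylsilyl)oxy]methyl}-4-[(triethylsilyl)oxy]hepta-2,5-dienoate
Product: 14 tert-butyl (2Z,4S,5E)-2-{[(tert-butyldimethylsilyl)oxy]methyl}-4-hydroxyhepta-2,5-dienoate
Conditions: HF·pyridine, pyridine, THF, 0 °C
Reagents that add atoms: none
Why: Selective desilylation; buffered HF cleaves the secondary triethylsilyl ether much faster than the primary tert-butyldimethylsilyl ether, and the hindered tert-butyl ester does not lactonise onto the freed γ-hydroxyl under these non-basic conditions.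

Step 9
Reactants: 14 tert-butyl (2Z,4S,5E)-2-{[(tert-butyldimethylsilyl)oxy]methyl}-4-hydroxyhepta-2,5-dienoate, 15 2-(bromomethyl)prop-2-enoic acid
Product: 16 tert-butyl (2Z,4S,5E)-4-{[2-(bromomethyl)prop-2-enoyl]oxy}-2-{[(tert-butyldimethylsilyl)oxy]methyl}hepta-2,5-dienoate
Conditions: DCC, DMAP (5 mol%), CH2Cl2, 0 °C
Reagents that add atoms: none
Why: Steglich esterification of the secondary allylic alcohol; cold conditions and little DMAP spare the allylic bromide, and O6 is now acylated by what becomes C12.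

Step 10
Reactants: 16 tert-butyl (2Z,4S,5E)-4-{[2-(bromomethyl)prop-2-enoyl]oxy}-2-{[(tert-butyldimethylsilyl)oxy]methyl}hepta-2,5-dienoate
Product: 17 tert-butyl (2Z)-3-[(2R)-4-(bromomethyl)-5-oxo-2,5-dihydrofuran-2-yl]-2-{[(tert-butyldimethylsilyl)oxy]methyl}prop-2-enoate
Conditions: second-generation Grubbs catalyst (5 mol%), CH2Cl2, 40 °C
Reagents that add atoms: none
Why: Ring-closing metathesis between the propenyl group and the 1,1-disubstituted acrylate closes the five-membered butenolide with loss of propene, while the trisubstituted, electron-poor C4=C5 alkene does not take part and C6 is untouched.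

Step 11
Reactants: 17 tert-butyl (2Z)-3-[(2R)-4-(bromomethyl)-5-oxo-2,5-dihydrofuran-2-yl]-2-{[(tert-butyldimethylsilyl)oxy]methyl}prop-2-enoate, 4 (3R)-3-hydroxy-3-methylpent-4-ynal
Product: 18 tert-butyl (2Z)-2-{[(tert-butyldimethylsilyl)oxy]methyl}-3-[(2R,3R)-3-[(1S,3R)-1,3-dihydroxy-3-methylpent-4-yn-1-yl]-4-methylidene-5-oxooxolan-2-yl]prop-2-enoate
Conditions: Zn dust, THF/sat. aq NH4Cl, 0 °C → rt
Reagents that add atoms: none
Why: Zinc-mediated Barbier allylation of an aldehyde by a 3-(bromomethyl)butenolide with γ-attack; the aldehyde adds to C7 on the ring face anti to the C6 side chain (trans lactone, 7R), and the Zimmerman–Traxler chair with the aldehyde substituent equatorial and the ring-locked (E)-allyl unit gives the anti adduct, the 8S alcohol, whose inversion is planned in the next step.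

Step 12
Reactants: 18 tert-butyl (2Z)-2-{[(tert-butyldimethylsilyl)oxy]methyl}-3-[(2R,3R)-3-[(1S,3R)-1,3-dihydroxy-3-methylpent-4-yn-1-yl]-4-methylidene-5-oxooxolan-2-yl]prop-2-enoate, 19 2-methylprop-2-enoic acid
Product: 20 tert-butyl (2Z)-2-{[(tert-butyldimethylsilyl)oxy]methyl}-3-[(2R,3R)-3-[(1R,3R)-3-hydroxy-3-methyl-1-[(2-methylprop-2-enoyl)oxy]pent-4-yn-1-yl]-4-methylidene-5-oxooxolan-2-yl]prop-2-enoate
Conditions: PPh3, DIAD, THF, 0 °C → rt
Reagents that add atoms: none
Why: Mitsunobu esterification, an SN2 displacement of the oxyphosphonium group by methacrylate that inverts C8 from S to the required R; the tertiary propargylic hydroxyl cannot be activated in this way and stays free.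

Step 13
Reactants: 20 tert-butyl (2Z)-2-{[(tert-butyldimethylsilyl)oxy]methyl}-3-[(2R,3R)-3-[(1R,3R)-3-hydroxy-3-methyl-1-[(2-methylprop-2-enoyl)oxy]pent-4-yn-1-yl]-4-methylidene-5-oxooxolan-2-yl]prop-2-enoate
Product: 22 (2Z)-2-{[(tert-butyldimethylsilyl)oxy]methyl}-3-[(2R,3R)-3-[(1R,3R)-3-hydroxy-3-methyl-1-[(2-methylprop-2-enoyl)oxy]pent-4-yn-1-yl]-4-methylidene-5-oxooxolan-2-yl]prop-2-enoic acid, via bis(trimethylsilyl) derivative 21 (not isolated)
Conditions: Me3SiOTf, 2,6-lutidine, CH2Cl2, 0 °C; then aq citric acid, THF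
Reagents that add atoms: none
Why: Silyl triflate-mediated cleavage of a tert-butyl ester (carbonyl silylation and loss of 2-methylpropene) leaves the tert-butyldimethylsilyl ether, the lactone and the methacrylate intact; the silyl ester and the transient tertiary trimethylsilyl ether are hydrolysed in the mildly acidic work-up.

Step 14
Reactants: 22 (2Z)-2-{[(tert-butyldimethylsilyl)oxy]methyl}-3-[(2R,3R)-3-[(1R,3R)-3-hydroxy-3-methyl-1-[(2-methylprop-2-enoyl)oxy]pent-4-yn-1-yl]-4-methylidene-5-oxooxolan-2-yl]prop-2-enoic acid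
Product: 23 (4Z,6R,7R,8R,10R) nine-membered lactone with O10 acylated by C3, ethynyl (C1≡C2) and methyl on C10, 8-methacrylate, trans-fused 6,12-α-methylene-γ-lactone and C15 tert-butyldimethylsilyl ether
Conditions: MNBA (2-methyl-6-nitrobenzoic anhydride), DMAP, Et3N, CH2Cl2 (1 mM, slow addition), rt
Reagents that add atoms: none
Why: Mixed-anhydride macrolactonisation with MNBA and DMAP (Shiina lactonisation) at high dilution; the ethynyl carbinol, the least hindered kind of tertiary alcohol and the only free hydroxyl, is acylated by the acylpyridinium, and the (Z)-alkene and the trans-lactone hold the two ends close enough for the nine-membered ring, with no stereocentre affected.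

Step 15
Reactants: 23 (4Z,6R,7R,8R,10R) nine-membered lactone with ethynyl on C10
Product: 24 (4Z,6R,7R,8R,10R) nine-membered lactone with acetyl (C1 ketone, C2 methyl) and methyl on C10, 8-methacrylate, trans-fused 6,12-α-methylene-γ-lactone and C15 tert-butyldimethylsilyl ether (key-step precursor)
Conditions: Ph3PAuCl (2 mol%), AgSbF6 (2 mol%), 1,4-dioxane/H2O, rt
Reagents that add atoms: water, O
Why: Gold-catalysed Markovnikov hydration of a terminal propargylic ester with anchimeric assistance; the ester carbonyl adds 5-exo-dig to the activated alkyne, water opens the dioxolenium ion and protodeauration leaves the methyl ketone with the acyl group back on O10, so C10 and the lactone are kept.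

Step 16
Reactants: 24 (4Z,6R,7R,8R,10R) nine-membered lactone with acetyl on C10 (key-step precursor)
Product: 26 [(2Z,4R,8R,9R,11R)-2-{[(tert-butyldimethylsilyl)oxy]methyl}-11-methyl-7-methylidene-6,12-dioxo-5,14-dioxatricyclo[9.2.1.0(4,8)]tetradeca-1(13),2-dien-9-yl] 2-methylprop-2-enoate, via bridged hemiketal 25 (not isolated)
Conditions: LiN(SiMe3)2 (2.2 equiv), THF, −78 °C; AcOH, −78 °C; then TsOH·H2O (cat.), CH2Cl2, rt
Reagents that add atoms: none
Why: Proposed new method: LiN(SiMe3)2 removes a C2 proton of the acetyl group, the only enolisable ketone site because C10 is quaternary, and the enolate adds to the lactone carbonyl C3 through a five-membered transition state to give the bridged hemiketal 25, in which C2–C3 already spans the nine-membered ring. The closest known reaction is the base-mediated O-to-C acyl transfer of acyclic tertiary α-acyloxy ketones followed by acid cyclodehydration of the resulting α'-hydroxy 1,3-diketone to a 3(2H)-furanone; its transannular, ring-expanding use is untested. The furanone closes 5-exo-trig (C2 onto C3), and the ten-membered carbocycle C1–C10 closes in the same bond formation, so no separate macrocyclisation is needed; acid then eliminates water across C2–C3. No lasting stereocentre is formed, since the hemiketal carbon C3 becomes sp2, and the (Z) geometry of C4=C5 is held by the ring. The step needs C3 to be chosen over the C12 lactone and the O8 methacrylate carbonyls, which would demand eight- and seven-membered transition states, and the low temperature with a cold acidic quench keeps the C10 oxygen from taking the neighbouring O8 acyl group.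

Step 17
Reactants: 26 15-O-(tert-butyldimethylsilyl) derivative of the target
Product: 27 [(2Z,4R,8R,9R,11R)-2-(hydroxymethyl)-11-methyl-7-methylidene-6,12-dioxo-5,14-dioxatricyclo[9.2.1.0(4,8)]tetradeca-1(13),2-dien-9-yl] 2-methylprop-2-enoate
Conditions: HF·pyridine, pyridine, THF, 0 °C
Reagents that add atoms: none
Why: Desilylation of the primary allylic silyl ether with buffered HF, conditions that do not touch the methacrylate, the α-methylene lactone or the furanone.

**Compound list**

1 | (E)-3-methylpent-2-en-4-yn-1-ol | C#C/C(C)=C/CO | starting material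
2 | [(2S,3S)-3-ethynyl-3-methyloxiran-2-yl]methanol | OC[C@@H]1O[C@@]1(C)C#C | intermediate
3 | (3R)-3-methylpent-4-yne-1,3-diol | OCC[C@@](C)(O)C#C | intermediate
4 | (3R)-3-hydroxy-3-methylpent-4-ynal | O=CC[C@@](C)(O)C#C | intermediate
5 | (E)-but-2-enal | C/C=C/C=O | starting material
6 | tert-butyldimethyl(prop-2-yn-1-yloxy)silane | C#CCO[Si](C)(C)C(C)(C)C | starting material
7 | (4S,5E)-1-[(tert-butyldimethylsilyl)oxy]hept-5-en-2-yn-4-ol | C/C=C/[C@H](O)C#CCO[Si](C)(C)C(C)(C)C | intermediate
8 | sodium cyclic alkenylalanate from 7 (O6–Al–C4 oxaluminole ring, two 2-methoxyethoxy ligands on Al, hydrogen on C5) | C/C=C/[C@@H]1O[Al-](OCCOC)(OCCOC)C(CO[Si](C)(C)C(C)(C)C)=C1.[Na+] | intermediate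
9 | (2Z,4S,5E)-1-[(tert-butyldimethylsilyl)oxy]-2-iodohepta-2,5-dien-4-ol | C/C=C/[C@H](O)/C=C(\I)CO[Si](C)(C)C(C)(C)C | intermediate
10 | (2Z,4S,5E)-1-[(tert-butyldimethylsilyl)oxy]-2-iodo-4-[(triethylsilyl)oxy]hepta-2,5-diene | C/C=C/[C@H](O[Si](CC)(CC)CC)/C=C(\I)CO[Si](C)(C)C(C)(C)C | intermediate
11 | di-tert-butyl dicarbonate | CC(C)(C)OC(=O)OC(=O)OC(C)(C)C | starting material
12 | {(2Z,4S,5E)-1-[(tert-butyldimethylsilyl)oxy]-4-[(triethylsilyl)oxy]hepta-2,5-dien-2-yl}magnesium chloride | C/C=C/[C@H](O[Si](CC)(CC)CC)/C=C(\[Mg]Cl)CO[Si](C)(C)C(C)(C)C | intermediate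
13 | tert-butyl (2Z,4S,5E)-2-{[(tert-butyldimethylsilyl)oxy]methyl}-4-[(triethylsilyl)oxy]hepta-2,5-dienoate | C/C=C/[C@H](O[Si](CC)(CC)CC)/C=C(\C(=O)OC(C)(C)C)CO[Si](C)(C)C(C)(C)C | intermediate
14 | tert-butyl (2Z,4S,5E)-2-{[(tert-butyldimethylsilyl)oxy]methyl}-4-hydroxyhepta-2,5-dienoate | C/C=C/[C@H](O)/C=C(\C(=O)OC(C)(C)C)CO[Si](C)(C)C(C)(C)C | intermediate
15 | 2-(bromomethyl)prop-2-enoic acid | C=C(CBr)C(=O)O | starting material
16 | tert-butyl (2Z,4S,5E)-4-{[2-(bromomethyl)prop-2-enoyl]oxy}-2-{[(tert-butyldimethylsilyl)oxy]methyl}hepta-2,5-dienoate | C/C=C/[C@H](OC(=O)C(=C)CBr)/C=C(\C(=O)OC(C)(C)C)CO[Si](C)(C)C(C)(C)C | intermediate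
17 | tert-butyl (2Z)-3-[(2R)-4-(bromomethyl)-5-oxo-2,5-dihydrofuran-2-yl]-2-{[(tert-butyldimethylsilyl)oxy]methyl}prop-2-enoate | O=C1O[C@H](/C=C(\C(=O)OC(C)(C)C)CO[Si](C)(C)C(C)(C)C)C=C1CBr | intermediate
18 | tert-butyl (2Z)-2-{[(tert-butyldimethylsilyl)oxy]methyl}-3-[(2R,3R)-3-[(1S,3R)-1,3-dihydroxy-3-methylpent-4-yn-1-yl]-4-methylidene-5-oxooxolan-2-yl]prop-2-enoate | C#C[C@](C)(O)C[C@H](O)[C@H]1C(=C)C(=O)O[C@@H]1/C=C(\C(=O)OC(C)(C)C)CO[Si](C)(C)C(C)(C)C | intermediate
19 | 2-methylprop-2-enoic acid | C=C(C)C(=O)O | starting material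
20 | tert-butyl (2Z)-2-{[(tert-butyldimethylsilyl)oxy]methyl}-3-[(2R,3R)-3-[(1R,3R)-3-hydroxy-3-methyl-1-[(2-methylprop-2-enoyl)oxy]pent-4-yn-1-yl]-4-methylidene-5-oxooxolan-2-yl]prop-2-enoate | C#C[C@](C)(O)C[C@@H](OC(=O)C(C)=C)[C@H]1C(=C)C(=O)O[C@@H]1/C=C(\C(=O)OC(C)(C)C)CO[Si](C)(C)C(C)(C)C | intermediate
21 | trimethylsilyl ester of 22 with the C10 hydroxyl as its trimethylsilyl ether | C#C[C@](C)(O[Si](C)(C)C)C[C@@H](OC(=O)C(C)=C)[C@H]1C(=C)C(=O)O[C@@H]1/C=C(\C(=O)O[Si](C)(C)C)CO[Si](C)(C)C(C)(C)C | intermediate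
22 | (2Z)-2-{[(tert-butyldimethylsilyl)oxy]methyl}-3-[(2R,3R)-3-[(1R,3R)-3-hydroxy-3-methyl-1-[(2-methylprop-2-enoyl)oxy]pent-4-yn-1-yl]-4-methylidene-5-oxooxolan-2-yl]prop-2-enoic acid | C#C[C@](C)(O)C[C@@H](OC(=O)C(C)=C)[C@H]1C(=C)C(=O)O[C@@H]1/C=C(\C(=O)O)CO[Si](C)(C)C(C)(C)C | intermediate
23 | (4Z,6R,7R,8R,10R) nine-membered lactone (O10–C3 ester) with ethynyl and methyl on C10, 8-methacrylate, trans-fused 6,12-α-methylene-γ-lactone, C15 tert-butyldimethylsilyl ether | C=C(C)C(=O)O[C@@H]1C[C@@](C#C)(C)OC(=O)/C(CO[Si](C)(C)C(C)(C)C)=C\[C@H]2OC(=O)C(=C)[C@@H]21 | intermediate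
24 | (4Z,6R,7R,8R,10R) nine-membered lactone (O10–C3 ester) with acetyl and methyl on C10, 8-methacrylate, trans-fused 6,12-α-methylene-γ-lactone, C15 tert-butyldimethylsilyl ether; key-step precursor | C=C(C)C(=O)O[C@@H]1C[C@@](C(C)=O)(C)OC(=O)/C(CO[Si](C)(C)C(C)(C)C)=C\[C@H]2OC(=O)C(=C)[C@@H]21 | intermediate
25 | (3R) bridged hemiketal: 3-hydroxy-2,3-dihydro form of 26 (C2–C3 single bond, hydroxyl on C3) | C=C(C)C(=O)O[C@@H]1C[C@@]2(C)O[C@](O)(CC2=O)/C(CO[Si](C)(C)C(C)(C)C)=C\[C@H]2OC(=O)C(=C)[C@@H]21 | intermediate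
26 | [(2Z,4R,8R,9R,11R)-2-{[(tert-butyldimethylsilyl)oxy]methyl}-11-methyl-7-methylidene-6,12-dioxo-5,14-dioxatricyclo[9.2.1.0(4,8)]tetradeca-1(13),2-dien-9-yl] 2-methylprop-2-enoate; key-step product | C=C(C)C(=O)O[C@@H]1C[C@@]2(C)OC(=CC2=O)/C(CO[Si](C)(C)C(C)(C)C)=C\[C@H]2OC(=O)C(=C)[C@@H]21 | intermediate
27 | [(2Z,4R,8R,9R,11R)-2-(hydroxymethyl)-11-methyl-7-methylidene-6,12-dioxo-5,14-dioxatricyclo[9.2.1.0(4,8)]tetradeca-1(13),2-dien-9-yl] 2-methylprop-2-enoate | C=C(C)C(=O)O[C@@H]1C[C@@]2(C)OC(=CC2=O)/C(CO)=C\[C@H]2OC(=O)C(=C)[C@@H]21 | target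

**Totals**

Total steps: 17. Longest linear sequence: 14 steps (steps 4–17, from 5 and 6); steps 1–3 form the second branch, which joins at step 11.

**Steps most likely to fail**

1. Step 16 (key step). The enolate may fail to reach the lactone carbonyl across the strained ring, or the C10 oxygen set free after acyl transfer may take the O8 acyl group, or the enolate may add in conjugate fashion to the methylene lactone.

2. Step 14. Bimolecular esterification (diolide and oligomer formation) may outrun closure of the nine-membered ring at the tertiary hydroxyl. The fallback sets out from 22 and comes back at 24, and so also replaces step 15. Slow addition of 22 to RuCl2(p-cymene)(PPh3) in toluene at 80 °C should add the carboxylate to the internal alkyne carbon C1 and give the ten-membered enol lactone F1. Its acyl group then moves to the neighbouring tertiary O10 with ring contraction as the enol becomes the methyl ketone. This is the ring-closing form of the known coupling of carboxylic acids with ethynyl carbinols to 2-oxoalkyl esters, and it needs no acylation of the hindered hydroxyl by an external activated acid.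

3. Step 12. Elimination toward C7 or C9, or a stalled displacement at the β-branched carbinol, may compete with inversion. The fallback sets out from 18 and comes back at 20. Selective sulfonylation of the secondary hydroxyl (ClCH2SO2Cl, pyridine, 0 °C) gives the O8 chloromethanesulfonate of 18 F2. Displacement with CsO2CC(CH3)=CH2 and 18-crown-6 in toluene at 50 °C then gives 20 with inversion, by sulfonate displacement in place of the redox condensation.

**Further compounds**

F1 | step 14 | ten-membered enol lactone (C3 carboxyl on the enol oxygen of C1, exocyclic C1=C2 methylene, free C10 hydroxyl) | C=C(C)C(=O)O[C@@H]1C[C@@](C)(O)C(=C)OC(=O)/C(CO[Si](C)(C)C(C)(C)C)=C\[C@H]2OC(=O)C(=C)[C@@H]21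
F2 | step 12 | O8 chloromethanesulfonate of 18 | C#C[C@](C)(O)C[C@H](OS(=O)(=O)CCl)[C@H]1C(=C)C(=O)O[C@@H]1/C=C(\C(=O)OC(C)(C)C)CO[Si](C)(C)C(C)(C)C
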